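**Plan**

1. Retrosynthetic cuts, in order: the aryl–CHO and aryl–CO bonds (arene dressed last); a C9=C10 alkene is added back; then C1–C5 and C7–C8 of the hydroazulene together; then, in the acyclic chain, C6=C7 (allene), C1–C2 (diene arm), C4–C5 (quaternary carbon) and C1′–CH2 (arene).
2. Enabling feature: the seven-membered ring is an allyl unit C5=C6–C7 joined at both ends to a four-carbon unit C8–C9–C10–C1. Its ring-fusion alkene C5=C6 (C6–H) is what a metal-bound allyl cation from an allene C5=C6=C7 leaves after (4+3) cycloaddition to a diene C1=C10–C9=C8 and 1,2-hydride shift. C2–C3–C4 is the tether, so the same event closes the five-membered ring.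
3. Forward order: arene–allyl coupling → quaternary C4 → diene → allene → five- and seven-membered rings in one step → C10 → isovaleryl and formyl groups → deprotection.
4. Stereochemistry: C4 from a copper-catalysed enantioselective SN2′ alkynylation; C1 and C7 in the cycloaddition (face by the chiral ligand on gold, C7 relative to C1 by the exo transition state of the W-shaped allyl cation); C10 by hydroxyl-directed hydrogenation from the face that carries H-1 and the C7 side chain.

Key step: step 15

Numbering (guaiane numbering of the bicycle): C1 (sp3) and C5 (sp2) are the ring-fusion carbons; C2–C3–C4 complete the five-membered ring (C4 quaternary, CH3 and CH2Ar); C6–C10 complete the seven-membered ring (C6 is =CH, C7 carries the C11 carbinol, C10 carries CH3). Primed numbers are arene positions (C1′ carries the CH2). Ar = 2,4,6-tris(methoxymethoxy)phenyl.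

Assumption: in the two ligand-controlled steps (7 and 15) the sense of induction is taken as drawn; if it proves opposite, the mirror-image ligand is used and nothing else changes.

Ligands: ligand A = chiral sulfonate-bearing imidazolinium salt (N-heterocyclic carbene precursor). Ligand B = (S)-BINOL-derived phosphoramidite with 9-anthracenyl groups at C3 and C3′ and an N,N-bis[(R)-1-phenylethyl]amino group.

Compounds 1, 3, 12, 20 and all unnumbered reagents are commercial.

Step 1
Reactants: 1 phloroglucinol
Product: 2 1,3,5-tris(methoxymethoxy)benzene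
Conditions: MOMCl, i-Pr2NEt, CH2Cl2, 0 °C → rt
Reagents that add atoms: chloromethyl methyl ether, COCCl
Why: Threefold O-alkylation gives the MOM ethers, which later direct ring lithiation and come off with mild acid.

Step 2
Reactants: 3 prenyl acetate
Product: 4 (E)-4-hydroxy-3-methylbut-2-en-1-yl acetate
Conditions: SeO2 (cat.), t-BuOOH, CH2Cl2, rt
Reagents that add atoms: tert-butyl hydroperoxide, CC(C)(C)OO
Why: Selenium dioxide allylic oxidation (ene reaction, then 2,3-sigmatropic shift) hydroxylates the (E)-methyl group of a trisubstituted alkene, so the E geometry of the later allylic phosphate is fixed here.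

Step 3
Reactants: 4 (E)-4-hydroxy-3-methylbut-2-en-1-yl acetate
Product: 5 (E)-4-bromo-3-methylbut-2-en-1-yl acetate
Conditions: CBr4, PPh3, CH2Cl2, 0 °C
Reagents that add atoms: carbon tetrabromide, BrC(Br)(Br)Br
Why: Appel bromination of a primary allylic alcohol should proceed without touching the acetate or the alkene geometry.

Step 4
Reactants: 2 1,3,5-tris(methoxymethoxy)benzene; 5 (E)-4-bromo-3-methylbut-2-en-1-yl acetate
Product: 8 (E)-3-methyl-4-[2,4,6-tris(methoxymethoxy)phenyl]but-2-en-1-yl acetate, via aryllithium 6 (not isolated), via arylmagnesium bromide 7 (not isolated)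
Conditions: n-BuLi, THF, 0 °C; MgBr2·OEt2, −20 °C; Li2CuCl4 (5 mol %), then 5, −40 → 0 °C
Reagents that add atoms: none
Why: Lithiation between two MOM-oxy groups (directed ortho metalation), then copper-catalysed coupling of the aryl Grignard reagent with the primary allylic bromide at its CH2Br carbon; the ester should survive at low temperature.

Step 5
Reactants: 8 (E)-3-methyl-4-[2,4,6-tris(methoxymethoxy)phenyl]but-2-en-1-yl acetate
Product: 9 (E)-3-methyl-4-[2,4,6-tris(methoxymethoxy)phenyl]but-2-en-1-ol
Conditions: K2CO3, MeOH, rt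
Reagents that add atoms: none
Why: Base-catalysed transesterification removes the acetate.

Step 6
Reactants: 9 (E)-3-methyl-4-[2,4,6-tris(methoxymethoxy)phenyl]but-2-en-1-ol
Product: 10 diethyl (E)-3-methyl-4-[2,4,6-tris(methoxymethoxy)phenyl]but-2-en-1-yl phosphate
Conditions: (EtO)2P(O)Cl, Et3N, DMAP (cat.), CH2Cl2, 0 °C
Reagents that add atoms: diethyl chlorophosphate, CCOP(=O)(Cl)OCC
Why: O-phosphorylation gives the leaving group needed for copper-catalysed allylic substitution.

Step 7
Reactants: 10 diethyl (E)-3-methyl-4-[2,4,6-tris(methoxymethoxy)phenyl]but-2-en-1-yl phosphate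
Product: 11 (S)-trimethyl{3-methyl-3-[2,4,6-tris(methoxymethoxy)benzyl]pent-4-en-1-yn-1-yl}silane
Conditions: Me3SiC≡CH, (i-Bu)2AlH, Et3N (cat.), hexanes, 55 °C; then 10, CuCl2·2H2O (5 mol %), ligand A (5.5 mol %), THF, −15 °C
Reagents that add atoms: trimethylsilylacetylene, C#C[Si](C)(C)C
Why: Copper–carbene-catalysed enantioselective allylic substitution (SN2′) of a trisubstituted allylic phosphate by an alkynylaluminium reagent puts the alkynyl group on the γ-carbon; the defined E alkene and the chiral ligand together set the quaternary centre C4.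

Step 8
Reactants: 12 prop-2-yn-1-ol
Product: 14 (E)-3-iodo-2-methylprop-2-en-1-ol, via alkenylalane 13 (not isolated)
Conditions: Me3Al, Cp2ZrCl2, CH2Cl2, 0 °C → rt; then I2, THF, −30 °C
Reagents that add atoms: trimethylaluminium, C[Al](C)C; iodine, II
Why: Zirconium-catalysed carboalumination (Negishi) adds methyl and aluminium syn across the alkyne with methyl on the internal carbon, and iodinolysis of the alkenylalane with retention gives the E vinyl iodide.

Step 9
Reactants: 14 (E)-3-iodo-2-methylprop-2-en-1-ol
Product: 15 (E)-3-iodo-2-methylprop-2-enal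
Conditions: MnO2, CH2Cl2, rt
Reagents that add atoms: none
Why: Manganese dioxide oxidises the allylic alcohol selectively and leaves the vinyl iodide and its geometry alone.

Step 10
Reactants: 15 (E)-3-iodo-2-methylprop-2-enal
Product: 16 (E)-1-iodo-2-methylbuta-1,3-diene
Conditions: Ph3PCH3Br, n-BuLi, THF, 0 °C; then 15, 0 °C (product kept as a solution)
Reagents that add atoms: methyltriphenylphosphonium bromide, C[P+](c1ccccc1)(c1ccccc1)c1ccccc1.[Br-]
Why: Wittig methylenation of the enal gives the diene without changing the trisubstituted alkene.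

Step 11
Reactants: 11 (S)-trimethyl{3-methyl-3-[2,4,6-tris(methoxymethoxy)benzyl]pent-4-en-1-yn-1-yl}silane; 16 (E)-1-iodo-2-methylbuta-1,3-diene
Product: 19 2-[(2R,5E)-2-ethynyl-2,6-dimethylocta-5,7-dien-1-yl]-1,3,5-tris(methoxymethoxy)benzene, via B-alkyl-9-borabicyclononane 17 (not isolated), via silylated dienyne 18 (not isolated)
Conditions: 9-BBN, THF, rt; then 16, Pd(dppf)Cl2 (5 mol %), AsPh3, Cs2CO3, DMF/THF/H2O, rt; then K2CO3, MeOH, rt
Reagents that add atoms: none
Why: Anti-Markovnikov hydroboration of the vinyl group (the silylalkyne is inert to 9-BBN), then B-alkyl Suzuki coupling with retention of the vinyl iodide geometry, builds the E diene arm; methanolysis then frees the terminal alkyne.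

Step 12
Reactants: 20 methyl 2-hydroxy-2-methylpropanoate
Product: 21 methyl 2-methyl-2-(triethylsilyloxy)propanoate
Conditions: Et3SiCl, imidazole, DMF, rt
Reagents that add atoms: chlorotriethylsilane, CC[Si](Cl)(CC)CC
Why: Silylation masks the tertiary hydroxyl that will become the C11 oxygen.

Step 13
Reactants: 21 methyl 2-methyl-2-(triethylsilyloxy)propanoate
Product: 22 2-methyl-2-(triethylsilyloxy)propanal
Conditions: (i-Bu)2AlH, CH2Cl2, −78 °C; Rochelle salt work-up
Reagents that add atoms: none
Why: Partial reduction of an α-silyloxy ester should stop at the aldehyde because the aluminium hemiacetal is stable at −78 °C.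

Step 14
Reactants: 19 2-[(2R,5E)-2-ethynyl-2,6-dimethylocta-5,7-dien-1-yl]-1,3,5-tris(methoxymethoxy)benzene; 22 2-methyl-2-(triethylsilyloxy)propanal
Product: 25 triethyl{[(6R,9E)-2,6,10-trimethyl-6-[2,4,6-tris(methoxymethoxy)benzyl]dodeca-3,4,9,11-tetraen-2-yl]oxy}silane (both allene-axis epimers), via N-tosylhydrazone 23 (not isolated), via diazoalkane 24 (not isolated)
Conditions: 22, TsNHNH2, 1,4-dioxane, rt; then 19, CuI (10 mol %), LiOt-Bu, 90 °C
Reagents that add atoms: none
Why: Copper-catalysed coupling of a terminal alkyne with a diazoalkane made in situ (carbene migratory insertion into the copper acetylide, then protonation at the far alkyne carbon) gives the 1,3-disubstituted allene; the carbene has no β-hydrogen, and the allene axis need not be controlled.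

Step 15
Reactants: 25 triethyl{[(6R,9E)-2,6,10-trimethyl-6-[2,4,6-tris(methoxymethoxy)benzyl]dodeca-3,4,9,11-tetraen-2-yl]oxy}silane
Product: 26 (1R,4R,7R)-4-[2,4,6-tris(methoxymethoxy)benzyl]-11-(triethylsilyloxy)guaia-5,9-diene
Conditions: AuCl(ligand B) (5 mol %), AgSbF6 (5 mol %), 4 Å molecular sieves, CH2Cl2, −15 °C → rt
Reagents that add atoms: none
Why: The cationic monovalent gold complex binds the allene and opens it to a planar gold-bound allyl cation (C5–C6–C7, gold on C6), which adds to the s-cis diene C1=C10–C9=C8 in one asynchronous (4C+3C) step through an exo-like (extended) transition state to give a cycloheptenyl gold carbene at C6; 1,2-hydride shift from C5 and loss of the metal then leave the C5=C6 alkene. The closest known reaction type is the gold- or platinum-catalysed intramolecular (4+3) cycloaddition of allenedienes, including its enantioselective phosphoramidite–gold form. The five-membered ring closes through the C1–C5 bond (the C2–C3–C4 tether brings the diene terminus C1 onto the allyl terminus C5, exo with respect to the diene), and the seven-membered ring closes through the C7–C8 bond as the second bond of the cycloaddition. C1 is set by the facial preference imposed by the chiral phosphoramidite (the C4 centre only tells CH3 from CH2Ar and should give little bias of its own), and C7 is set relative to C1 by the W geometry of the allyl cation (tether and silyloxyisopropyl group both outside) together with the extended transition state, which places the C7 side chain cis to H-1; both allene-axis epimers converge because the cation is planar. The step needs (4+3) over (4+2) selectivity and hydride shift from C5, not C7: a cation at the secondary C7 is destabilised by the β-silyloxy group, which disfavours both the 1,2-alkyl shift that leads to ring contraction and hydride departure from C7, while hydride departure from C5 leaves positive character on a tertiary carbon with no withdrawing group. The silyl ether keeps the C11 oxygen from adding to the activated allene.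

Step 16
Reactants: 26 (1R,4R,7R)-4-[2,4,6-tris(methoxymethoxy)benzyl]-11-(triethylsilyloxy)guaia-5,9-diene
Product: 27 (1R,4R,7R)-4-[2,4,6-tris(methoxymethoxy)benzyl]guaia-5,9-dien-11-ol
Conditions: Bu4NF, THF, 0 → 40 °C
Reagents that add atoms: none
Why: Fluoride cleaves the silyl ether and leaves the aryl MOM ethers intact, freeing the hydroxyl that directs the next step.

Step 17
Reactants: 27 (1R,4R,7R)-4-[2,4,6-tris(methoxymethoxy)benzyl]guaia-5,9-dien-11-ol
Product: 28 (1R,4R,7R,10R)-4-[2,4,6-tris(methoxymethoxy)benzyl]guai-5-en-11-ol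
Conditions: [Ir(cod)(PCy3)(py)]PF6 (5 mol %), H2 (1 atm), CH2Cl2, 0 °C, stopped after one equivalent of H2
Reagents that add atoms: none
Why: Hydroxyl-directed hydrogenation: iridium bound to the C11 hydroxyl, which sits on the ring face that carries H-1, should deliver hydrogen to that face of C9=C10 (also its outer face in the folded cycloheptadiene), giving H-10 cis to H-1 (10R); C5=C6 should be spared because its outer face is blocked by the arylmethyl group on quaternary C4 and its inner face by the ring.

Step 18
Reactants: 28 (1R,4R,7R,10R)-4-[2,4,6-tris(methoxymethoxy)benzyl]guai-5-en-11-ol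
Product: 30 3′-(1-hydroxy-3-methylbutyl) derivative of 28 (both carbinol epimers), via C3′,O11-dilithio derivative 29 (not isolated)
Conditions: n-BuLi (2.2 equiv), TMEDA, THF, −20 → 0 °C; isovaleraldehyde, −78 °C; aq. NH4Cl
Reagents that add atoms: 3-methylbutanal, CC(C)CC=O
Why: After the alkoxide forms, directed ortho metalation at a ring position flanked by two MOM-oxy groups (the two free positions are equivalent) and addition to the aldehyde install the isovaleryl carbon skeleton; the new carbinol centre is oxidised away in step 20.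

Step 19
Reactants: 30 3′-(1-hydroxy-3-methylbutyl) derivative of 28
Product: 32 5′-formyl-3′-(1-hydroxy-3-methylbutyl) derivative of 28, via trilithio derivative 31 (not isolated)
Conditions: n-BuLi (3.3 equiv), THF, −20 → 0 °C; DMF, −78 → 0 °C; aq. NH4Cl
Reagents that add atoms: N,N-dimethylformamide, CN(C)C=O
Why: The two alkoxides protect themselves, and the last ring position, again flanked by two MOM-oxy groups, is lithiated (directed ortho metalation) and formylated.

Step 20
Reactants: 32 5′-formyl-3′-(1-hydroxy-3-methylbutyl) derivative of 28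
Product: 33 tris(methoxymethyl) ether of the target
Conditions: 1,1,1-triacetoxy-1,1-dihydro-1,2-benziodoxol-3(1H)-one, NaHCO3, CH2Cl2, 0 °C → rt
Reagents that add atoms: none
Why: The hypervalent iodine oxidant (Dess–Martin oxidation) converts the secondary benzylic alcohol into the aryl ketone; the tertiary alcohol cannot be oxidised and the alkene and aldehyde should be inert.

Step 21
Reactants: 33 tris(methoxymethyl) ether of the target
Product: 34 target compound
Conditions: HCl (0.3 M in MeOH), 0 °C → rt, stopped as soon as the last MOM group is gone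
Reagents that add atoms: none
Why: Acid-catalysed acetal exchange removes the three MOM groups, each ortho to a carbonyl and so readily cleaved, under dilute acid and short contact that the tertiary alcohol and the hindered alkene should tolerate.

**Compound list**

1 | phloroglucinol | Oc1cc(O)cc(O)c1 | starting material
2 | 1,3,5-tris(methoxymethoxy)benzene | COCOc1cc(OCOC)cc(OCOC)c1 | intermediate
3 | prenyl acetate | CC(C)=CCOC(C)=O | starting material
4 | (E)-4-hydroxy-3-methylbut-2-en-1-yl acetate | CC(=O)OC/C=C(C)/CO | intermediate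
5 | (E)-4-bromo-3-methylbut-2-en-1-yl acetate | CC(=O)OC/C=C(C)/CBr | intermediate
6 | 2,4,6-tris(methoxymethoxy)phenyllithium | [Li]c1c(OCOC)cc(OCOC)cc1OCOC | intermediate
7 | 2,4,6-tris(methoxymethoxy)phenylmagnesium bromide | Br[Mg]c1c(OCOC)cc(OCOC)cc1OCOC | intermediate
8 | (E)-3-methyl-4-[2,4,6-tris(methoxymethoxy)phenyl]but-2-en-1-yl acetate | CC(=O)OC/C=C(C)/Cc1c(OCOC)cc(OCOC)cc1OCOC | intermediate
9 | (E)-3-methyl-4-[2,4,6-tris(methoxymethoxy)phenyl]but-2-en-1-ol | OC/C=C(C)/Cc1c(OCOC)cc(OCOC)cc1OCOC | intermediate
10 | diethyl (E)-3-methyl-4-[2,4,6-tris(methoxymethoxy)phenyl]but-2-en-1-yl phosphate | CCOP(=O)(OCC)OC/C=C(C)/Cc1c(OCOC)cc(OCOC)cc1OCOC | intermediate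
11 | (S)-trimethyl{3-methyl-3-[2,4,6-tris(methoxymethoxy)benzyl]pent-4-en-1-yn-1-yl}silane | C[Si](C)(C)C#C[C@@](C)(Cc1c(OCOC)cc(OCOC)cc1OCOC)C=C | intermediate
12 | prop-2-yn-1-ol | C#CCO | starting material
13 | (E)-alkenylalane: dimethylaluminium alkoxide of 3-(dimethylalumanyl)-2-methylprop-2-en-1-ol | C[Al](C)/C=C(C)/CO[Al](C)C | intermediate
14 | (E)-3-iodo-2-methylprop-2-en-1-ol | OC/C(C)=C/I | intermediate
15 | (E)-3-iodo-2-methylprop-2-enal | O=C/C(C)=C/I | intermediate
16 | (E)-1-iodo-2-methylbuta-1,3-diene | C=C/C(C)=C/I | intermediate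
17 | 9-{(R)-3-methyl-5-(trimethylsilyl)-3-[2,4,6-tris(methoxymethoxy)benzyl]pent-4-yn-1-yl}-9-borabicyclo[3.3.1]nonane | C[Si](C)(C)C#C[C@@](C)(Cc1c(OCOC)cc(OCOC)cc1OCOC)CCB1C2CCCC1CCC2 | intermediate
18 | trimethyl{(3R,6E)-3,7-dimethyl-3-[2,4,6-tris(methoxymethoxy)benzyl]nona-6,8-dien-1-yn-1-yl}silane | C[Si](C)(C)C#C[C@@](C)(Cc1c(OCOC)cc(OCOC)cc1OCOC)CC/C=C(C)/C=C | intermediate
19 | 2-[(2R,5E)-2-ethynyl-2,6-dimethylocta-5,7-dien-1-yl]-1,3,5-tris(methoxymethoxy)benzene | C#C[C@@](C)(Cc1c(OCOC)cc(OCOC)cc1OCOC)CC/C=C(C)/C=C | intermediate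
20 | methyl 2-hydroxy-2-methylpropanoate | COC(=O)C(C)(C)O | starting material
21 | methyl 2-methyl-2-(triethylsilyloxy)propanoate | CC[Si](CC)(CC)OC(C)(C)C(=O)OC | intermediate
22 | 2-methyl-2-(triethylsilyloxy)propanal | CC[Si](CC)(CC)OC(C)(C)C=O | intermediate
23 | 4-methyl-N′-[2-methyl-2-(triethylsilyloxy)propylidene]benzenesulfonohydrazide | CC[Si](CC)(CC)OC(C)(C)/C=N/NS(=O)(=O)c1ccc(C)cc1 | intermediate
24 | 1-diazo-2-methyl-2-(triethylsilyloxy)propane | CC[Si](CC)(CC)OC(C)(C)C=[N+]=[N-] | intermediate
25 | triethyl{[(6R,9E)-2,6,10-trimethyl-6-[2,4,6-tris(methoxymethoxy)benzyl]dodeca-3,4,9,11-tetraen-2-yl]oxy}silane, both allene-axis epimers | CC[Si](CC)(CC)OC(C)(C)C=C=C[C@@](C)(Cc1c(OCOC)cc(OCOC)cc1OCOC)CC/C=C(C)/C=C | intermediate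
26 | (1R,4R,7R)-4-[2,4,6-tris(methoxymethoxy)benzyl]-11-(triethylsilyloxy)guaia-5,9-diene; H-1 cis to the arylmethyl group and to the C7 side chain | COCOc1cc(OCOC)c(C[C@@]2(C)CC[C@H]3C2=C[C@H](C(C)(C)O[Si](CC)(CC)CC)CC=C3C)c(OCOC)c1 | intermediate
27 | (1R,4R,7R)-4-[2,4,6-tris(methoxymethoxy)benzyl]guaia-5,9-dien-11-ol | COCOc1cc(OCOC)c(C[C@@]2(C)CC[C@H]3C2=C[C@H](C(C)(C)O)CC=C3C)c(OCOC)c1 | intermediate
28 | (1R,4R,7R,10R)-4-[2,4,6-tris(methoxymethoxy)benzyl]guai-5-en-11-ol | COCOc1cc(OCOC)c(C[C@@]2(C)CC[C@H]3C2=C[C@H](C(C)(C)O)CC[C@H]3C)c(OCOC)c1 | intermediate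
29 | C3′,O11-dilithio derivative of 28 | COCOc1c([Li])c(OCOC)c(C[C@@]2(C)CC[C@H]3C2=C[C@H](C(C)(C)O[Li])CC[C@H]3C)c(OCOC)c1 | intermediate
30 | 28 carrying a 1-hydroxy-3-methylbutyl group at C3′, both carbinol epimers | COCOc1c(C(O)CC(C)C)c(OCOC)c(C[C@@]2(C)CC[C@H]3C2=C[C@H](C(C)(C)O)CC[C@H]3C)c(OCOC)c1 | intermediate
31 | C5′-lithio bis(lithium alkoxide) of 30 | COCOc1c(C(O[Li])CC(C)C)c(OCOC)c(C[C@@]2(C)CC[C@H]3C2=C[C@H](C(C)(C)O[Li])CC[C@H]3C)c(OCOC)c1[Li] | intermediate
32 | 30 carrying a formyl group at C5′ | COCOc1c(C(O)CC(C)C)c(OCOC)c(C[C@@]2(C)CC[C@H]3C2=C[C@H](C(C)(C)O)CC[C@H]3C)c(OCOC)c1C=O | intermediate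
33 | tris(methoxymethyl) ether of the target (5′-formyl, 3′-(3-methylbutanoyl)) | COCOc1c(C(=O)CC(C)C)c(OCOC)c(C[C@@]2(C)CC[C@H]3C2=C[C@H](C(C)(C)O)CC[C@H]3C)c(OCOC)c1C=O | intermediate
34 | target: (1R,4R,7R,10R)-4-[(3-formyl-2,4,6-trihydroxy-5-(3-methylbutanoyl)phenyl)methyl]guai-5-en-11-ol | CC(C)CC(=O)c1c(O)c(C=O)c(O)c(C[C@@]2(C)CC[C@H]3C2=C[C@H](C(C)(C)O)CC[C@H]3C)c1O | target

**Step count**

Total: 21 steps. Longest linear sequence: 15 steps (2, 3, 4, 5, 6, 7, 11, 14, 15, 16, 17, 18, 19, 20, 21), counted from prenyl acetate 3.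

**Steps most likely to fail**

Step 15. The diene may approach the gold-bound allyl cation from either face with little discrimination, because the C4 centre only distinguishes CH3 from CH2Ar and the ligand may not overrule or may oppose it. The cation may also be captured by the silyloxy or an ortho MOM-oxy oxygen before the diene arrives. The fallback replaces ligand control by a removable stereocentre on the tether; it sets out from 11 (and uses 16 and 22) and returns at 27. Enyne 11 is hydroborated with 9-BBN (borane 17) and oxidised with NaBO3·4H2O to the primary alcohol F1, which the periodinane of step 20 oxidises to the aldehyde F2. Iodine–lithium exchange on 16 (t-BuLi, Et2O, −78 °C) gives the dienyllithium F3, which adds to F2; after an NH4Cl quench the (2R)-carbinol F4 is separated by chromatography from its (2S)-epimer F5. Silylation of F4 (t-BuMe2SiCl, imidazole, DMF) gives the silyl ether F6, and K2CO3/MeOH gives the terminal alkyne F7. Copper-catalysed coupling with 22 and TsNHNH2 as in step 14 (through 23 and 24) gives the allene F8. An achiral catalyst, AuCl[P(t-Bu)2(2-biphenylyl)]/AgSbF6, should then give the cycloadduct F9. The face is now fixed by allylic 1,3-strain between C2 and the C10 methyl: the C2 hydrogen eclipses the alkene, the tether carbon C3 and the silyloxy group lie on opposite faces, and the allyl cation must arrive on the face of C3, so the silyloxy group ends cis to H-1. Bu4NF removes both silyl groups to give the diol F10. The secondary hydroxyl is converted into the phenyl thionocarbonate F11 (PhOC(S)Cl, pyridine, DMAP) and removed with Bu3SnH/AIBN (Barton–McCombie deoxygenation, at high stannane concentration to outrun a 1,2-vinyl shift of the C2 radical) to give 27.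

Step 17. The C11 hydroxyl is homoallylic to C5=C6, so chelation may deliver hydrogen to that alkene as well, or an iridium hydride may move the C9=C10 alkene before it is reduced. The fallback replaces directed delivery by steric control and exchanges the order of desilylation and reduction; it sets out from 26 and returns at 28. The silyl ether 26 is hydrogenated without a directing group (H2, 1 atm, PtO2, EtOAc). C5=C6 is shielded on its outer face by the arylmethyl group on quaternary C4. In the folded cycloheptadiene the C1–C5 bond occupies the inner face of C9=C10 and pseudo-axial H-1 the outer face, so hydrogen should add from the outer face, cis to H-1, giving the silyl ether F12. Bu4NF then gives 28.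

Step 14. The copper carbene may be consumed by cyclopropanation of the diene, azine formation or a 1,2-shift before it couples with the hindered copper acetylide. The fallback builds the allene in two stages by carbonyl addition and SN2′ reduction; it sets out from 19 and 22 and returns at 25. Alkyne 19 is deprotonated with i-PrMgCl·LiCl to the alkynylmagnesium chloride F13, which adds to 22 to give, after an NH4Cl quench, the propargylic alcohol F14 (both carbinol epimers). Methyl chloroformate and pyridine give the methyl carbonate F15. Copper hydride-catalysed anti-SN2′ reduction (CuCl(IPr), NaOt-Bu, polymethylhydrosiloxane, toluene) delivers hydride to C5 and expels the carbonate to give 25.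

**Further compounds**

F1 | step 15 | (S)-3-methyl-5-(trimethylsilyl)-3-[2,4,6-tris(methoxymethoxy)benzyl]pent-4-yn-1-ol | C[Si](C)(C)C#C[C@@](C)(Cc1c(OCOC)cc(OCOC)cc1OCOC)CCO
F2 | step 15 | (S)-3-methyl-5-(trimethylsilyl)-3-[2,4,6-tris(methoxymethoxy)benzyl]pent-4-ynal | C[Si](C)(C)C#C[C@@](C)(Cc1c(OCOC)cc(OCOC)cc1OCOC)CC=O
F3 | step 15 | (E)-(2-methylbuta-1,3-dien-1-yl)lithium | [Li]/C=C(C)/C=C
F4 | step 15 | (2R)-hydroxy derivative of 18 (hydroxyl on the tether carbon next to the diene, C2 of the later bicycle) | C[Si](C)(C)C#C[C@@](C)(Cc1c(OCOC)cc(OCOC)cc1OCOC)C[C@@H](O)/C=C(C)/C=C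
F5 | step 15 | (2S)-epimer of F4 at the carbinol carbon | C[Si](C)(C)C#C[C@@](C)(Cc1c(OCOC)cc(OCOC)cc1OCOC)C[C@H](O)/C=C(C)/C=C
F6 | step 15 | tert-butyldimethylsilyl ether of F4 | C[Si](C)(C)C#C[C@@](C)(Cc1c(OCOC)cc(OCOC)cc1OCOC)C[C@@H](O[Si](C)(C)C(C)(C)C)/C=C(C)/C=C
F7 | step 15 | terminal alkyne from F6 (2-silyloxy analogue of 19) | C#C[C@@](C)(Cc1c(OCOC)cc(OCOC)cc1OCOC)C[C@@H](O[Si](C)(C)C(C)(C)C)/C=C(C)/C=C
F8 | step 15 | 2-(tert-butyldimethylsilyloxy) analogue of allene 25 | CC[Si](CC)(CC)OC(C)(C)C=C=C[C@@](C)(Cc1c(OCOC)cc(OCOC)cc1OCOC)C[C@@H](O[Si](C)(C)C(C)(C)C)/C=C(C)/C=C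
F9 | step 15 | 2-(tert-butyldimethylsilyloxy) analogue of cycloadduct 26, silyloxy group cis to H-1 | COCOc1cc(OCOC)c(C[C@@]2(C)C[C@@H](O[Si](C)(C)C(C)(C)C)[C@H]3C2=C[C@H](C(C)(C)O[Si](CC)(CC)CC)CC=C3C)c(OCOC)c1
F10 | step 15 | 2-hydroxy analogue of 27 (2,11-diol) | COCOc1cc(OCOC)c(C[C@@]2(C)C[C@@H](O)[C@H]3C2=C[C@H](C(C)(C)O)CC=C3C)c(OCOC)c1
F11 | step 15 | O-phenyl thionocarbonate of F10 at the C2 hydroxyl | COCOc1cc(OCOC)c(C[C@@]2(C)C[C@@H](OC(=S)Oc4ccccc4)[C@H]3C2=C[C@H](C(C)(C)O)CC=C3C)c(OCOC)c1
F12 | step 17 | (1R,4R,7R,10R)-4-[2,4,6-tris(methoxymethoxy)benzyl]-11-(triethylsilyloxy)guai-5-ene | COCOc1cc(OCOC)c(C[C@@]2(C)CC[C@H]3C2=C[C@H](C(C)(C)O[Si](CC)(CC)CC)CC[C@H]3C)c(OCOC)c1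
F13 | step 14 | alkynylmagnesium chloride from 19 | Cl[Mg]C#C[C@@](C)(Cc1c(OCOC)cc(OCOC)cc1OCOC)CC/C=C(C)/C=C
F14 | step 14 | propargylic alcohol from 19 and 22, both carbinol epimers | CC[Si](CC)(CC)OC(C)(C)C(O)C#C[C@@](C)(Cc1c(OCOC)cc(OCOC)cc1OCOC)CC/C=C(C)/C=C
F15 | step 14 | methyl carbonate of F14 | CC[Si](CC)(CC)OC(C)(C)C(OC(=O)OC)C#C[C@@](C)(Cc1c(OCOC)cc(OCOC)cc1OCOC)CC/C=C(C)/C=C
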